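What I wanted to know was how strongly the rate of making product at 10% conversion in the flask answers to the enzyme charged, although neither earlier run varied that charge.

| flask | substrate | enzyme | remark |
|---|---|---|---|
| grey | 0.085 M | 4.1 µM | run made earlier |
| blue | 0.34 M | 4.1 µM | run made earlier |
| flask | 0.17 M | 4.1 µM |  |

| grey: time / min | grey: product / % | blue: time / min | blue: product / % |
|---|---|---|---|
| 0.667 | 45.2 | 0.667 | 21.6 |
| 1.00 | 52.0 | 1.00 | 25.1 |
| 2.00 | 57.9 | 2.00 | 29.0 |
| 3.00 | 59.5 | 3.00 | 29.8 |
| 5.00 | 58.4 | 5.00 | 29.8 |
| 8.00 | 59.7 | 8.00 | 30.3 |

(readings scatter by 0.5 percentage points)

1. apparent order in enzyme when 10% of the substrate are converted (percent change of the rate of making product for one percent more enzyme charged)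

- the earlier runs were read with a standard deviation of 0.5 percentage points
- no earlier run changes the charge of enzyme; that part of a forecast is a guess

Both runs levelled off, grey at 59.2% and blue at 30.0% of their charges, with 40.8% and 70.0% of the substrate still standing, so I took the enzyme to be dying and counted turnovers. If it dies at its own pace, a charge of enzyme has a fixed lifetime work, the total turnover number, and the integrated Michaelis form, Km·ln(charged c(substrate)/c(substrate)) plus the c(substrate) consumed, prices any conversion against it. Setting both plateaus equal to one budget gave Km 0.0954 M and a budget of 0.136 M, about 33100 turnovers per enzyme at saturation. The flask's 10% cost 0.0271 M, so it used 19.9% of the budget, and I carried this fraction of the lifetime work used by the moment of looking forward as the budget share. The living enzyme then stands at the unspent part, and one percent more enzyme shrinks the share by one percent of itself, so the order is the reciprocal of the unspent part, 1.25.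

The weak link was the single budget for both charges, so I tested it on readings I had not used: at 0.667 min grey had used 70.5% and blue 71.1%, on 4.00 times the substrate. How the dying depends on enzyme stayed a guess.

The forecast stood at 1.25, on the ground that “More enzyme reaches 10% sooner, with less decay”. The flask gave 1.2.

    enzyme → spent catalyst (k = 1.70 min⁻¹)
    substrate + enzyme → product + enzyme, rate k2*[substrate]*[enzyme]/(1 + ([substrate]/Km2) + ([product]/Kp2)) (0.0850 M, 0.110 M, k = 12000 M⁻¹ s⁻¹)

By its own clock, 1.7 min⁻¹ over the 0.117 min to that conversion, the flask's enzyme had lost 18.1% of its charge, against my budget share of 19.9%, and the reciprocal of the part still living is 1.22. The simulated run without the step from enzyme to spent catalyst loses no enzyme, so its reciprocal is one, and its order falls from 1.2 to 1.0, the largest single effect on the order. Priced by the same integrated form, the 45.2% of product in the flask at 8.00 min came to a budget share of 98.8%, above the 19.9% at the moment of looking.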